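The route rests on cutting the tetronic acid (ring A) back to a squarate-derived cyclobutenone. Lactone carbonyl C2, methyl-bearing C3, oxygenated C4 and ylidene carbon C5 are the four ring carbons of a 4-alkyl-4-hydroxy-3-methoxy-2-methylcyclobutenone, and its carbinol oxygen becomes O1. One Pb(OAc)4 oxidation breaks the strained carbinol–ketone bond, closes the five-membered lactone through O1–C2 bond formation and installs the (Z)-C5=C6 alkene, leaving the C7 stereocentre untouched. The precursor carries only an (R)-2-methylpent-4-enyl chain. The oxidant-sensitive difuran half is attached afterwards by B-alkyl Suzuki coupling at C10–C11, and O-demethylation ends the synthesis.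

Key step: step 5

Numbering used: ring A = O1, C2 (lactone C=O), C3 (methyl), C4 (oxygenated), C5; chain = C6 (ylidene CH), C7 (methyl-bearing stereocentre), C8–C10, C11 (methyl-bearing alkene carbon), C12, C13, C14; ring B = the 2,4-disubstituted furan; ring C = the 3-substituted furan. Target configuration: 5Z, 7R, 11E.

Assumption (a): 9 and 10 should form as mixtures of epimers at the carbinol or acetal carbon and 15 as a racemate; these centres later become sp2 or CH2, so no control is needed.

Assumption (b): the S descriptor of 5 becomes R in 6 without any bond at the stereocentre being touched, because the CIP priorities of the two CH2 arms change.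

Assumption (c): metal alkoxides, and the lithium tetronate of step 12, that are only protonated on work-up are treated as salt forms of the numbered product.

Step 1
Reactants: 1 dimethyl squarate
Product: 4 3-methoxy-4-methylcyclobut-3-ene-1,2-dione, via lithium alkoxide adduct 2 (not isolated), via trifluoroacetate ester 3 (not isolated)
Conditions: MeLi (1.05 equiv), THF, −78 °C; (CF3CO)2O, −78 °C; then H2O, rt
Reagents that add atoms: methyllithium, [Li]C; water, O
Why: Methyllithium should add once (1,2-addition) to a squarate carbonyl at −78 °C, and the trifluoroacetylated adduct should ionise and hydrolyse on work-up with loss of methanol (the standard squarate 1,2-addition/transposition sequence) to give the 3-alkyl-4-alkoxycyclobutenedione, the transient racemic carbinol centre being destroyed.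

Step 2
Reactants: 5 (S)-3-bromo-2-methylpropan-1-ol
Product: 6 (R)-2-methylpent-4-en-1-ol
Conditions: CH2=CHMgBr (3 equiv), CuI (cat.), THF, −30 °C to rt; 1 M HCl quench
Reagents that add atoms: vinylmagnesium bromide, C=C[Mg]Br
Why: In this copper-catalysed Grignard cross-coupling (Kochi type) the first equivalent of Grignard reagent forms the magnesium alkoxide and the vinyl cuprate displaces the primary bromide at CH2, so the stereocentre is a spectator.

Step 3
Reactants: 6 (R)-2-methylpent-4-en-1-ol
Product: 7 (R)-5-iodo-4-methylpent-1-ene
Conditions: I2, PPh3, imidazole, CH2Cl2, 0 °C to rt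
Reagents that add atoms: iodine, II
Why: Appel-type iodination (Garegg–Samuelsson conditions) should replace the primary hydroxyl by iodide through SN2 displacement at CH2, one carbon away from the stereocentre, which is not involved.

Step 4
Reactants: 7 (R)-5-iodo-4-methylpent-1-ene; 4 3-methoxy-4-methylcyclobut-3-ene-1,2-dione
Product: 9 4-hydroxy-3-methoxy-2-methyl-4-[(R)-2-methylpent-4-enyl]cyclobut-2-enone (both epimers at the carbinol carbon), via alkyllithium 8 (not isolated)
Conditions: t-BuLi (2.1 equiv), Et2O–pentane, −78 °C; then added to 4, THF, −78 °C; aq. NH4Cl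
Reagents that add atoms: none
Why: Lithium–iodine exchange should give the primary alkyllithium (a 4-pentenyllithium, which does not cyclise), and its 1,2-addition should occur at the ketone-like carbonyl next to the methoxy-bearing carbon and not at the vinylogous ester carbonyl, which places methyl and methoxy at the future C3 and C4; the new carbinol centre is uncontrolled and both epimers are carried on.

Step 5
Reactants: 9 4-hydroxy-3-methoxy-2-methyl-4-[(R)-2-methylpent-4-enyl]cyclobut-2-enone
Product: 11 (Z)-4-methoxy-3-methyl-5-[(R)-2-methylpent-4-enylidene]furan-2(5H)-one, via 5-acetoxy lactone 10 (not isolated)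
Conditions: Pb(OAc)4 (1.2 equiv), PhMe, rt; then DBU (1.1 equiv), 0 °C, short contact
Reagents that add atoms: none
Why: Ligand exchange gives a tetravalent lead alkoxide of the tertiary carbinol, which fragments by cleaving the strained ring bond between the carbinol carbon and the ketone carbon, leaving a ketone at the former carbinol carbon and an acyl cation equivalent at the former ketone carbon while lead becomes divalent. The new ketone oxygen captures the acyl carbon in a 5-exo O-acylation (the acyl C=O stays outside the new ring), which closes ring A with O1–C2 bond formation and leaves an oxocarbenium ion at C5. This ion loses a C6 proton directly or is trapped by acetate as the 5-acetoxy lactone 10, from which DBU removes AcOH across C5–C6. The closest known reaction type is the Pb(OAc)4 oxidative ring expansion of squarate-derived 4-hydroxycyclobut-2-enones to 5-acetoxy- and 5-ylidene-furan-2(5H)-ones. No stereocentre is created: the alkene should be Z because the E isomer would force C7 against the C4 methoxy group, and C7 keeps its configuration because only C6–H is removed and the base contact is short. The step needs cleavage toward the acyl carbon and not toward the vinylic carbon or the side-chain CH2, which ring strain plus acyl stabilisation secure, and it needs the oxidant to spare the rest of the molecule, which is secured by the slow reaction of Pb(OAc)4 with an isolated terminal alkene at room temperature and by the absence of the furans at this stage.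

Step 6
Reactants: 12 3-bromofuran; 13 4-bromo-2-furaldehyde
Product: 15 (4-bromofuran-2-yl)(furan-3-yl)methanol (racemic), via furan-3-yllithium 14 (not isolated)
Conditions: n-BuLi, THF, −78 °C; then 13, −78 °C; aq. NH4Cl
Reagents that add atoms: none
Why: Bromine–lithium exchange at −78 °C should give furan-3-yllithium (kept cold so that it does not isomerise to the 2-lithio species), which adds 1,2 to the aldehyde faster than it exchanges with the ring bromide; the racemic carbinol centre is removed in step 7.

Step 7
Reactants: 15 (4-bromofuran-2-yl)(furan-3-yl)methanol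
Product: 16 4-bromo-2-(furan-3-ylmethyl)furan
Conditions: Et3SiH (3 equiv), CF3CO2H, CH2Cl2, −20 °C, short reaction time
Reagents that add atoms: none
Why: In this ionic hydrogenation the acid ionises the doubly furyl-stabilised carbinol and excess Et3SiH should trap the cation by hydride transfer at low temperature before it can alkylate another furan, the ring bromide lowering the nucleophilicity of its own furan.

Step 8
Reactants: 17 pent-3-yn-1-ol
Product: 18 5-iodopent-2-yne
Conditions: I2, PPh3, imidazole, CH2Cl2, 0 °C to rt
Reagents that add atoms: iodine, II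
Why: Appel-type iodination of an unhindered primary alcohol by SN2 displacement should leave the internal alkyne unaffected.

Step 9
Reactants: 18 5-iodopent-2-yne; 16 4-bromo-2-(furan-3-ylmethyl)furan
Product: 20 2-(furan-3-ylmethyl)-4-(pent-3-yn-1-yl)furan, via pent-3-yn-1-ylzinc iodide 19 (not isolated)
Conditions: Zn dust, LiCl, THF, 40 °C; then 16, Pd(OAc)2 (cat.), SPhos, THF, rt to 50 °C
Reagents that add atoms: none
Why: LiCl-promoted zinc insertion into the primary iodide should give an alkylzinc that tolerates the internal alkyne, and Negishi sp3–sp2 cross-coupling with the electron-rich 3-bromofuran position should be fast with the bulky biarylphosphine SPhos, which also suppresses β-hydride elimination.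

Step 10
Reactants: 20 2-(furan-3-ylmethyl)-4-(pent-3-yn-1-yl)furan
Product: 22 4-[(E)-4-iodopent-3-en-1-yl]-2-(furan-3-ylmethyl)furan, via alkenylzirconocene chloride 21 (not isolated)
Conditions: Cp2Zr(H)Cl (2.2 equiv), THF, 50 °C; then I2, THF, −78 to 0 °C
Reagents that add atoms: iodine, II
Why: Hydrozirconation (syn addition of Zr–H) of the methyl alkyne with excess Cp2Zr(H)Cl under equilibrating conditions should place zirconium on the less hindered, methyl-bearing carbon, and iodinolysis with retention should give the (E)-2-iodo-2-alkene, the furans being inert to the hydride and exposed to iodine only briefly at low temperature.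

Step 11
Reactants: 11 (Z)-4-methoxy-3-methyl-5-[(R)-2-methylpent-4-enylidene]furan-2(5H)-one; 22 4-[(E)-4-iodopent-3-en-1-yl]-2-(furan-3-ylmethyl)furan
Product: 24 (5Z)-5-[(2R,6E)-9-[5-(furan-3-ylmethyl)furan-3-yl]-2,6-dimethylnon-6-en-1-ylidene]-4-methoxy-3-methylfuran-2(5H)-one, via B-alkyl-9-BBN adduct 23 (not isolated)
Conditions: 9-BBN dimer (0.75 equiv), THF, 0 °C to rt; then 22, PdCl2(dppf) (5 mol%), AsPh3, Cs2CO3, DMF–H2O, rt
Reagents that add atoms: none
Why: 9-BBN should hydroborate only the terminal alkene (anti-Markovnikov), and B-alkyl Suzuki–Miyaura coupling of the borane with the alkenyl iodide under mild aqueous carbonate should form the C10–C11 bond with retention of the E geometry, while the vinylogous carbonate lactone, the ylidene and C7 are inert under these conditions.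

Step 12
Reactants: 24 (5Z)-5-[(2R,6E)-9-[5-(furan-3-ylmethyl)furan-3-yl]-2,6-dimethylnon-6-en-1-ylidene]-4-methoxy-3-methylfuran-2(5H)-one
Product: 25 (5Z)-5-[(2R,6E)-9-[5-(furan-3-ylmethyl)furan-3-yl]-2,6-dimethylnon-6-en-1-ylidene]-4-hydroxy-3-methylfuran-2(5H)-one
Conditions: LiCl (10 equiv), DMF, 90 °C; then cold 0.1 M HCl to pH 3
Reagents that add atoms: none
Why: Chloride should attack the O-methyl group of the vinylogous carbonate in an SN2 dealkylation that releases the stabilised tetronate anion, which is protonated by a brief cold acidification mild enough for the furans, no stereocentre or alkene being touched.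

Compound list
1 | dimethyl squarate (3,4-dimethoxycyclobut-3-ene-1,2-dione) | COC1=C(OC)C(=O)C1=O | starting material
2 | lithium 2,3-dimethoxy-1-methyl-4-oxocyclobut-2-en-1-olate (racemic) | COC1=C(OC)C(C)(O[Li])C1=O | intermediate
3 | 2,3-dimethoxy-1-methyl-4-oxocyclobut-2-en-1-yl trifluoroacetate (racemic) | COC1=C(OC)C(C)(OC(=O)C(F)(F)F)C1=O | intermediate
4 | 3-methoxy-4-methylcyclobut-3-ene-1,2-dione | COC1=C(C)C(=O)C1=O | intermediate
5 | (S)-3-bromo-2-methylpropan-1-ol | OC[C@H](C)CBr | starting material
6 | (R)-2-methylpent-4-en-1-ol | OC[C@H](C)CC=C | intermediate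
7 | (R)-5-iodo-4-methylpent-1-ene | IC[C@H](C)CC=C | intermediate
8 | (S)-(2-methylpent-4-en-1-yl)lithium | [Li]C[C@H](C)CC=C | intermediate
9 | 4-hydroxy-3-methoxy-2-methyl-4-[(R)-2-methylpent-4-enyl]cyclobut-2-enone (both epimers at the carbinol carbon) | CC1=C(OC)C(O)(C[C@H](C)CC=C)C1=O | intermediate
10 | 5-acetoxy-4-methoxy-3-methyl-5-[(R)-2-methylpent-4-enyl]furan-2(5H)-one (both C5 epimers) | CC1=C(OC)C(OC(C)=O)(C[C@H](C)CC=C)OC1=O | intermediate
11 | (Z)-4-methoxy-3-methyl-5-[(R)-2-methylpent-4-enylidene]furan-2(5H)-one | CC1=C(OC)/C(=C/[C@H](C)CC=C)OC1=O | intermediate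
12 | 3-bromofuran | Brc1ccoc1 | starting material
13 | 4-bromo-2-furaldehyde | O=Cc1cc(Br)co1 | starting material
14 | furan-3-yllithium | [Li]c1ccoc1 | intermediate
15 | (4-bromofuran-2-yl)(furan-3-yl)methanol (racemic) | OC(c1ccoc1)c1cc(Br)co1 | intermediate
16 | 4-bromo-2-(furan-3-ylmethyl)furan | Brc1coc(Cc2ccoc2)c1 | intermediate
17 | pent-3-yn-1-ol | CC#CCCO | starting material
18 | 5-iodopent-2-yne | CC#CCCI | intermediate
19 | pent-3-yn-1-ylzinc iodide | CC#CCC[Zn]I | intermediate
20 | 2-(furan-3-ylmethyl)-4-(pent-3-yn-1-yl)furan | CC#CCCc1coc(Cc2ccoc2)c1 | intermediate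
21 | chlorobis(cyclopentadienyl)[(E)-5-[5-(furan-3-ylmethyl)furan-3-yl]pent-2-en-2-yl]zirconium | C/C(=C\CCc1coc(Cc2ccoc2)c1)[Zr](Cl)(C1C=CC=C1)C1C=CC=C1 | intermediate
22 | 4-[(E)-4-iodopent-3-en-1-yl]-2-(furan-3-ylmethyl)furan | C/C(I)=C\CCc1coc(Cc2ccoc2)c1 | intermediate
23 | (Z)-5-[(R)-5-(9-borabicyclo[3.3.1]nonan-9-yl)-2-methylpentylidene]-4-methoxy-3-methylfuran-2(5H)-one | CC1=C(OC)/C(=C/[C@H](C)CCCB2C3CCCC2CCC3)OC1=O | intermediate
24 | (5Z)-5-[(2R,6E)-9-[5-(furan-3-ylmethyl)furan-3-yl]-2,6-dimethylnon-6-en-1-ylidene]-4-methoxy-3-methylfuran-2(5H)-one | CC1=C(OC)/C(=C/[C@H](C)CCC/C(C)=C/CCc2coc(Cc3ccoc3)c2)OC1=O | intermediate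
25 | (5Z)-5-[(2R,6E)-9-[5-(furan-3-ylmethyl)furan-3-yl]-2,6-dimethylnon-6-en-1-ylidene]-4-hydroxy-3-methylfuran-2(5H)-one | CC1=C(O)/C(=C/[C@H](C)CCC/C(C)=C/CCc2coc(Cc3ccoc3)c2)OC1=O | target

Total step count: 12.

Longest linear sequence: 6 steps (steps 2, 3, 4, 5, 11, 12 from 5; equally steps 6, 7, 9, 10, 11, 12 from 12 and 13).

Steps most likely to fail

Step 5. The lead alkoxide may fragment in an unwanted direction, the oxidant may attack the terminal alkene, loss of acetic acid may be incomplete or give E/Z mixtures, and prolonged base contact may erode C7 through vinylogous deprotonation. The fallback keeps the squarate logic but separates ring expansion from dehydrogenation. It sets out from 9: thermolysis in refluxing toluene or xylene should open the cyclobutenone to the vinylketene, whose enol oxygen closes onto the ketene to give 4-methoxy-3-methyl-5-[(R)-2-methylpent-4-enyl]furan-2(5H)-one F1. Deprotonation at C5 with LiN(iPr)2 at −78 °C and trapping with PhSeCl should give 4-methoxy-3-methyl-5-[(R)-2-methylpent-4-enyl]-5-(phenylselanyl)furan-2(5H)-one F2. Oxidation with H2O2 at 0 °C should give the selenoxide F3, whose syn-elimination can involve only C6–H. A trace of I2 would equilibrate any E isomer, and the sequence comes back to the route at 11.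

Step 11. Transmetalation from boron may be slow, so that β-hydride elimination or protodeboronation competes, and the aqueous base may open the ylidene lactone. The fallback replaces the borane by an organozinc and avoids aqueous base in the coupling. It sets out from 11: hydroboration with 9-BBN as in the route (borane 23) and buffered oxidation with NaBO3·4H2O should give (Z)-5-[(R)-5-hydroxy-2-methylpentylidene]-4-methoxy-3-methylfuran-2(5H)-one F4. I2, PPh3 and imidazole should then give (Z)-5-[(R)-5-iodo-2-methylpentylidene]-4-methoxy-3-methylfuran-2(5H)-one F5. Zinc insertion (Zn dust, LiCl, THF) should give the alkylzinc iodide F6, and Negishi coupling with 22 (Pd(PPh3)4, THF) comes back to the route at 24.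

Step 7. The furfuryl-type cation may alkylate another furan (oligomerisation) or the rings may open before hydride capture, and over-reduction of a furan is possible on long exposure to acid. The fallback removes the oxygen under basic conditions with no cation. It sets out from 15: oxidation with MnO2 in CH2Cl2 should give (4-bromofuran-2-yl)(furan-3-yl)methanone F7. N2H4·H2O in EtOH should give (4-bromofuran-2-yl)(furan-3-yl)methanone hydrazone F8, and Wolff–Kishner reduction under Cram conditions (KOtBu, DMSO, rt) comes back to the route at 16.

Further compounds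
F1 | step 5 | 4-methoxy-3-methyl-5-[(R)-2-methylpent-4-enyl]furan-2(5H)-one (both C5 epimers) | CC1=C(OC)C(C[C@H](C)CC=C)OC1=O
F2 | step 5 | 4-methoxy-3-methyl-5-[(R)-2-methylpent-4-enyl]-5-(phenylselanyl)furan-2(5H)-one (both C5 epimers) | CC1=C(OC)C([Se]c2ccccc2)(C[C@H](C)CC=C)OC1=O
F3 | step 5 | 4-methoxy-3-methyl-5-[(R)-2-methylpent-4-enyl]-5-(phenylseleninyl)furan-2(5H)-one | CC1=C(OC)C([Se](=O)c2ccccc2)(C[C@H](C)CC=C)OC1=O
F4 | step 11 | (Z)-5-[(R)-5-hydroxy-2-methylpentylidene]-4-methoxy-3-methylfuran-2(5H)-one | CC1=C(OC)/C(=C/[C@H](C)CCCO)OC1=O
F5 | step 11 | (Z)-5-[(R)-5-iodo-2-methylpentylidene]-4-methoxy-3-methylfuran-2(5H)-one | CC1=C(OC)/C(=C/[C@H](C)CCCI)OC1=O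
F6 | step 11 | [(R,Z)-5-(3-methoxy-4-methyl-5-oxofuran-2(5H)-ylidene)-4-methylpentyl]zinc iodide | CC1=C(OC)/C(=C/[C@H](C)CCC[Zn]I)OC1=O
F7 | step 7 | (4-bromofuran-2-yl)(furan-3-yl)methanone | O=C(c1ccoc1)c1cc(Br)co1
F8 | step 7 | (4-bromofuran-2-yl)(furan-3-yl)methanone hydrazone | NN=C(c1ccoc1)c1cc(Br)co1
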